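**Assumption:** planaic acid has no stereocentre and is achiral, so there is no enantiomer to select. Phenoxide and carboxylate salts count as ionised forms of the numbered neutral compounds and get no number of their own.

## Retrosynthetic overview
1. Planaic acid ⇒ its constitutional isomer, the depside that carries 2'-OH and CO2Me. The last step moves the ester methyl onto the 2'-oxygen, which forms the O–CH3 bond and frees the CO2H in one operation.
2. That depside ⇒ aryl ester C–O disconnection (key bond) into 2,4-dimethoxy-6-pentylbenzoic acid and methyl olivetolate, joined at the free, non-chelated 4-OH.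
3. The acid ⇒ methyl olivetolate as well (exhaustive O-methylation, then saponification), so one purchased building block supplies both halves.
4. No ring is formed and no C–C bond is made. Both benzene rings, both pentyl chains and both carboxyl carbons come with methyl olivetolate.

## Route

**Step 1**
Reactants: 1 methyl olivetolate (methyl 2,4-dihydroxy-6-pentylbenzoate)
Product: 3 2,4-dimethoxy-6-pentylbenzoic acid, via methyl 2,4-dimethoxy-6-pentylbenzoate 2 (not isolated)
Conditions: MeI (3 equiv), powdered KOH (6 equiv), DMSO, rt, 2 h; then H2O, 95 °C, 12 h; then 2 M HCl, 0 °C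
Reagents that add atoms: iodomethane, CI; potassium hydroxide, [K+].[OH-] (its oxygen becomes the OH oxygen of the CO2H group)
Why: Williamson O-methylation in KOH/DMSO alkylates both phenoxides, including the chelated 2-OH, and the poorly solvated hydroxide of hot aqueous DMSO then saponifies the di-ortho-substituted ester (BAc2) in the same pot; no stereocentre is formed.

**Step 2**
Reactants: 3 2,4-dimethoxy-6-pentylbenzoic acid; 1 methyl olivetolate
Product: 5 methyl 4-[(2,4-dimethoxy-6-pentylbenzoyl)oxy]-2-hydroxy-6-pentylbenzoate, via 2,4-dimethoxy-6-pentylbenzoic trifluoroacetic anhydride 4 (not isolated)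
Conditions: TFAA (5 equiv), toluene, 0 °C to rt, 3 h; aq NaHCO3 work-up
Reagents that add atoms: trifluoroacetic anhydride, O=C(OC(=O)C(F)(F)F)C(F)(F)F (its CF3CO group sits only in 4 and is gone in 5)
Why: This is the standard TFAA mixed-anhydride (acylium-type) depside esterification, in which the electron-rich hindered acyl group of 4 is taken up only by the free 4-OH of 1 because the 2-OH is hydrogen-bonded to and flanked by the ester carbonyl; no stereocentre is formed.

**Step 3**
Reactants: 5 methyl 4-[(2,4-dimethoxy-6-pentylbenzoyl)oxy]-2-hydroxy-6-pentylbenzoate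
Product: 7 planaic acid (4-[(2,4-dimethoxy-6-pentylbenzoyl)oxy]-2-methoxy-6-pentylbenzoic acid), via methyl planaate 6 (not isolated)
Conditions: KOt-Bu (1.00 equiv), THF, 0 °C, evaporate; LiI (30 mol %), DMA (0.5 M), sealed tube, 120 °C, 24 h; then 1 M HCl, 0 °C
Reagents that add atoms: none
Why: Proposed new method: iodide-shuttled O-to-O methyl transposition, a net isomerisation of a methyl salicylate salt into a 2-methoxybenzoate salt. Iodide removes the ester methyl by SN2 at carbon (alkyl–oxygen fission, the only path open at a di-ortho-substituted ester), the iodomethane formed O-methylates the 2'-phenoxide of a second molecule to give 6, and iodide then dealkylates neutral 6 to potassium planaate and returns iodomethane, so I−/MeI carry a chain driven by moving the charge from a phenoxide (pKa about 10) to a carboxylate (pKa about 4). The depside ester offers iodide no sp3 C–O carbon and its carbonyl is shielded by 2-OMe and 6-pentyl, and any ring-ether demethylation is undone by the retained MeI because planaate is the thermodynamic sink of the methyl distribution. The closest known reaction types are LiI (Krapcho-type) SN2 cleavage of hindered methyl esters, Williamson methylation of phenoxides, and methyl salicylate acting as a methyl donor towards carboxylates; no stereocentre is formed.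

## Compound list
1 | methyl olivetolate (methyl 2,4-dihydroxy-6-pentylbenzoate) | CCCCCc1cc(O)cc(O)c1C(=O)OC | starting material
2 | methyl 2,4-dimethoxy-6-pentylbenzoate | CCCCCc1cc(OC)cc(OC)c1C(=O)OC | intermediate (not isolated)
3 | 2,4-dimethoxy-6-pentylbenzoic acid | CCCCCc1cc(OC)cc(OC)c1C(=O)O | intermediate
4 | 2,4-dimethoxy-6-pentylbenzoic trifluoroacetic anhydride | CCCCCc1cc(OC)cc(OC)c1C(=O)OC(=O)C(F)(F)F | intermediate (not isolated)
5 | methyl 4-[(2,4-dimethoxy-6-pentylbenzoyl)oxy]-2-hydroxy-6-pentylbenzoate | CCCCCc1cc(OC(=O)c2c(CCCCC)cc(OC)cc2OC)cc(O)c1C(=O)OC | intermediate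
6 | methyl planaate (methyl 4-[(2,4-dimethoxy-6-pentylbenzoyl)oxy]-2-methoxy-6-pentylbenzoate) | CCCCCc1cc(OC(=O)c2c(CCCCC)cc(OC)cc2OC)cc(OC)c1C(=O)OC | intermediate (not isolated)
7 | planaic acid (achiral) | CCCCCc1cc(OC(=O)c2c(CCCCC)cc(OC)cc2OC)cc(OC)c1C(=O)O | target

## Count
- Total steps: 3
- Longest linear sequence: 3 (1 → 3 → 5 → 7). Compound 1 enters twice, in step 1 and in step 2.

## Steps most likely to fail

**Step 3 (the new step).**
- Risks: at 120 °C the 2'-phenoxide may attack the depside carbonyl of a neighbouring molecule and scramble the acyl group. Iodide turnover on the ester methyl may also be too slow at catalytic loading.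
- Fallback (known chemistry): change the carboxyl mask from methyl to benzyl, so that O-methylation and unmasking become two separate, mild, classical reactions.
- It sets out from 3 and comes back at 7. Purchased olivetolic acid F1 is esterified at the carboxylate only (BnBr, KHCO3, DMF, rt) to benzyl olivetolate F2. Acid 3 and F2 are joined with TFAA in toluene (again through 4) to benzyl 4-[(2,4-dimethoxy-6-pentylbenzoyl)oxy]-2-hydroxy-6-pentylbenzoate F3. MeI and K2CO3 in refluxing acetone methylate the 2'-OH to give benzyl planaate F4. Hydrogenolysis (H2, 10% Pd/C, EtOAc, rt) then gives 7 without touching the depside ester.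

**Step 2.**
- Risks: the acylium-type species may C-acylate the very electron-rich ring of 1, or may also acylate the 2-OH.
- Fallback: switch from cationic acyl transfer in acid to anionic acyl transfer with an isolated acyl halide.
- It sets out from 3 and comes back at 5. Acid 3 with (COCl)2 and catalytic DMF in CH2Cl2 gives 2,4-dimethoxy-6-pentylbenzoyl chloride F5, isolated by evaporation. F5 is added to 1 and K2CO3 (1.1 equiv) in acetone at 0 °C to rt. Only the more acidic, non-chelated 4-OH is ionised there, and the phenoxide oxygen rather than the ring carbon is acylated.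

**Step 1.**
- Risks: saponification of the di-ortho-substituted ester 2 may stall, and forcing it may cause decarboxylation.
- Fallback: break the other ester bond, alkyl–oxygen instead of acyl–oxygen, so the shielded carbonyl is never attacked.
- It sets out from 2 (isolated after the methylation) and comes back at 3. Lithium propane-1-thiolate in DMPU (or HMPA) at rt removes the ester methyl by SN2, leaving the aryl methyl ethers intact at this temperature. Cold dilute HCl then liberates 3. No new compound is made.

## Further compounds
F1 | step 3 | olivetolic acid (2,4-dihydroxy-6-pentylbenzoic acid; purchased) | CCCCCc1cc(O)cc(O)c1C(=O)O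
F2 | step 3 | benzyl olivetolate (benzyl 2,4-dihydroxy-6-pentylbenzoate) | CCCCCc1cc(O)cc(O)c1C(=O)OCc1ccccc1
F3 | step 3 | benzyl 4-[(2,4-dimethoxy-6-pentylbenzoyl)oxy]-2-hydroxy-6-pentylbenzoate | CCCCCc1cc(OC(=O)c2c(CCCCC)cc(OC)cc2OC)cc(O)c1C(=O)OCc1ccccc1
F4 | step 3 | benzyl planaate (benzyl 4-[(2,4-dimethoxy-6-pentylbenzoyl)oxy]-2-methoxy-6-pentylbenzoate) | CCCCCc1cc(OC(=O)c2c(CCCCC)cc(OC)cc2OC)cc(OC)c1C(=O)OCc1ccccc1
F5 | step 2 | 2,4-dimethoxy-6-pentylbenzoyl chloride | CCCCCc1cc(OC)cc(OC)c1C(=O)Cl
F0 | step 1 | none | none
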